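**Assumption:** atoms are labelled with tuberostemonine-type position numbers (N4–C9a=C1 enamine; C9 carbinol; C10 ethyl-bearing; C11–O and C12 at the fusion of the ring-C lactone, C13 methyl-bearing; C3 carrying the side-chain lactone with C18–O and C20 methyl). Rings: A azepane, B pyrroline, C cyclohexene, D fused lactone, E side-chain lactone.

## Retrosynthetic overview

1. Rings A and C are closed last: N4–C5 by N-alkylation of a cyclic imine, and C1–C12 by enamine Michael addition to a butenolide, which also sets C12 and C13.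
2. Ring B comes from C9a=N4 condensation of a γ-amino ketone, made from a γ-nitro ketone. Nitromethane is the N4–C3 linchpin: C3–C18 by anti-selective nitroaldol (then ring E by lactonisation), C2–C3 by nitronate Michael addition.
3. The Michael acceptor is an α'-hydroxy vinyl ketone: C9–C9a from 1-lithio-1-methoxyallene (acryloyl anion equivalent) and a Weinreb amide; C8–C9 and the C9 configuration from a chelation-controlled Grignard addition; ring D (as butenolide) by methacrylate ring-closing metathesis.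
4. C10/C11 come from an auxiliary-controlled syn-aldol with acrolein; C20 from an auxiliary-controlled allylation, followed by ozonolysis to the nitroaldol aldehyde.
5. Ring order: D (as butenolide) → E → B → A → C.

## Route

Step 1
Reactants: 1 (S)-4-benzyl-1,3-oxazolidin-2-one; 2 butanoyl chloride
Product: 3 (S)-4-benzyl-3-butanoyl-1,3-oxazolidin-2-one
Conditions: n-BuLi, THF, −78 °C; then 2, −78 → 0 °C
Reagents that add atoms: none
Why: N-acylation of the lithiated oxazolidinone installs the butanoyl unit that becomes C9, C10 and the ethyl group; no stereocentre is formed.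

Step 2
Reactants: 3 (S)-4-benzyl-3-butanoyl-1,3-oxazolidin-2-one; 4 acrolein
Product: 5 (S)-4-benzyl-3-[(2S,3R)-2-ethyl-3-hydroxypent-4-enoyl]-1,3-oxazolidin-2-one
Conditions: Bu2BOTf, iPr2NEt, CH2Cl2, −78 → 0 °C; 4, −78 → 0 °C; then pH 7 buffer, MeOH, H2O2, 0 °C
Reagents that add atoms: none
Why: Evans syn-aldol reaction: the Z-boron enolate reacts through a Zimmerman–Traxler chair on the face away from the benzyl group, setting C10 (S) and C11 (R) in the required syn relationship.

Step 3
Reactants: 5 (S)-4-benzyl-3-[(2S,3R)-2-ethyl-3-hydroxypent-4-enoyl]-1,3-oxazolidin-2-one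
Product: 6 (2S,3R)-2-ethyl-3-hydroxy-N-methoxy-N-methylpent-4-enamide
Conditions: MeNH(OMe)·HCl, AlMe3, CH2Cl2, −15 → 0 °C; aq. HCl work-up
Reagents that add atoms: N,O-dimethylhydroxylamine hydrochloride, CNOC.Cl
Why: Weinreb transamidation by the aluminium amide, assisted by the free β-hydroxyl, cleaves the auxiliary without touching C10 or C11.

Step 4
Reactants: 6 (2S,3R)-2-ethyl-3-hydroxy-N-methoxy-N-methylpent-4-enamide; 7 methoxyallene
Product: 9 (5S,6R)-5-ethyl-6-hydroxy-3-methoxyocta-1,2,7-trien-4-one, via 1-lithio-1-methoxyallene 8 (not isolated)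
Conditions: 7 (2.5 equiv), n-BuLi (2.4 equiv), THF, −78 °C; then 6, −78 → −40 °C; aq. NH4Cl; crude product used at once
Reagents that add atoms: none
Why: Acylation of an acyl anion equivalent: 1-lithio-1-methoxyallene (a masked acryloyl anion) adds once to the Weinreb amide through a stable chelated tetrahedral intermediate, forming the C9–C9a bond between two carbons that are both carbonyl-type electrophilic carbons.

Step 5
Reactants: 9 (5S,6R)-5-ethyl-6-hydroxy-3-methoxyocta-1,2,7-trien-4-one; 10 1-bromo-4-chlorobutane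
Product: 13 (4R,5S,6R)-4-(4-chlorobutyl)-5-ethyl-4,6-dihydroxyocta-1,7-dien-3-one, via 4-chlorobutylmagnesium bromide 11 (not isolated), via allenyl carbinol 12 (not isolated)
Conditions: 10, Mg, THF, 0 °C (gives 11, 3 equiv); 9, THF/CH2Cl2, −78 °C; then 1 M HCl, THF, 0 → 23 °C
Reagents that add atoms: water, O
Why: Chelation-controlled Grignard addition: the magnesium alkoxide at C11 chelates the C9 ketone in a six-membered ring, so the 4-chlorobutyl group enters anti to the C10 ethyl group and sets C9 (R); acid hydrolysis of the methoxyallene enol ether then unveils the α'-hydroxy vinyl ketone.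

Step 6
Reactants: 13 (4R,5S,6R)-4-(4-chlorobutyl)-5-ethyl-4,6-dihydroxyocta-1,7-dien-3-one; 14 nitromethane
Product: 15 (5R,6S,7R)-5-(4-chlorobutyl)-6-ethyl-5,7-dihydroxy-1-nitronon-8-en-4-one
Conditions: 14 (10 equiv), DBU (0.1 equiv), THF, 0 °C
Reagents that add atoms: none
Why: Nitro-Michael addition: the nitronate of nitromethane (an aminomethyl anion equivalent) adds to the reactive α'-hydroxy enone, joining C2 and C3 (both normally electrophilic) and bringing in the future N4; no stereocentre is formed.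

Step 7
Reactants: 15 (5R,6S,7R)-5-(4-chlorobutyl)-6-ethyl-5,7-dihydroxy-1-nitronon-8-en-4-one; 16 methacrylic anhydride
Product: 17 (3R,4S,5R)-5-(4-chlorobutyl)-4-ethyl-5-hydroxy-9-nitro-6-oxonon-1-en-3-yl 2-methylprop-2-enoate
Conditions: 16 (1.3 equiv), DMAP (0.1 equiv), pyridine, CH2Cl2, 0 °C
Reagents that add atoms: none
Why: DMAP-catalysed acylation is selective for the secondary allylic C11 hydroxyl over the hindered tertiary C9 hydroxyl, and pyridine is too weak a base to ionise the nitroalkane.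

Step 8
Reactants: 17 (3R,4S,5R)-5-(4-chlorobutyl)-4-ethyl-5-hydroxy-9-nitro-6-oxonon-1-en-3-yl 2-methylprop-2-enoate
Product: 18 (5R)-5-[(3S,4R)-4-(4-chlorobutyl)-4-hydroxy-8-nitro-5-oxooctan-3-yl]-3-methylfuran-2(5H)-one
Conditions: second-generation Grubbs catalyst (H2IMes)(PCy3)Cl2Ru=CHPh (5 mol %), toluene, 80 °C
Reagents that add atoms: none
Why: Ring-closing metathesis of the allylic methacrylate forms the α-methyl butenolide (ring D in unsaturated form) with loss of ethene; existing stereocentres are untouched.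

Step 9
Reactants: 19 (R)-4-benzyl-3-propanoyl-1,3-oxazolidin-2-one; 20 allyl iodide
Product: 21 (R)-4-benzyl-3-[(2S)-2-methylpent-4-enoyl]-1,3-oxazolidin-2-one
Conditions: NaN(SiMe3)2, THF, −78 °C; then 20, −78 → −45 °C
Reagents that add atoms: none
Why: Evans asymmetric alkylation: the chelated Z-sodium enolate is allylated on the face opposite the benzyl group, setting C20 (S).

Step 10
Reactants: 21 (R)-4-benzyl-3-[(2S)-2-methylpent-4-enoyl]-1,3-oxazolidin-2-one
Product: 22 methyl (2S)-2-methylpent-4-enoate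
Conditions: NaOMe (0.2 equiv), MeOH, 0 °C
Reagents that add atoms: methanol, CO
Why: Methoxide-catalysed methanolysis at the exocyclic imide carbonyl removes the auxiliary at 0 °C without epimerising C20.

Step 11
Reactants: 22 methyl (2S)-2-methylpent-4-enoate
Product: 23 methyl (2S)-2-methyl-4-oxobutanoate
Conditions: O3, CH2Cl2, −78 °C; then PPh3, −78 → 23 °C
Reagents that add atoms: ozone, [O-][O+]=O
Why: Ozonolysis with reductive work-up cleaves the terminal alkene to the aldehyde that becomes C18.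

Step 12
Reactants: 18 (5R)-5-[(3S,4R)-4-(4-chlorobutyl)-4-hydroxy-8-nitro-5-oxooctan-3-yl]-3-methylfuran-2(5H)-one; 23 methyl (2S)-2-methyl-4-oxobutanoate
Product: 25 (5R)-5-[(3S,4R,8R)-4-(4-chlorobutyl)-4-hydroxy-8-[(2S,4S)-4-methyl-5-oxooxolan-2-yl]-8-nitro-5-oxooctan-3-yl]-3-methylfuran-2(5H)-one, via nitro alcohol 24 (not isolated)
Conditions: 23 (1.5 equiv), valine-derived chiral P-spiro tetraaminophosphonium chloride (5 mol %, the enantiomer that gives the 3R,18S anti adduct), KOtBu (5 mol %), THF, −78 °C; then TsOH·H2O (0.2 equiv), CH2Cl2, 23 °C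
Reagents that add atoms: none
Why: Catalytic asymmetric anti-selective nitroaldol (Henry) reaction: the chiral phosphonium nitronate of 18 adds to aldehyde 23, forming the C3–C18 bond between two normally electrophilic carbons and setting C3 (R) and C18 (S) under catalyst control; acid-catalysed lactonisation with retention at C18 then gives the cis-2,4-disubstituted ring E before any further basic step.

Step 13
Reactants: 25 (5R)-5-[(3S,4R,8R)-4-(4-chlorobutyl)-4-hydroxy-8-[(2S,4S)-4-methyl-5-oxooxolan-2-yl]-8-nitro-5-oxooctan-3-yl]-3-methylfuran-2(5H)-one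
Product: 27 (5R)-5-[(3S,4R)-8-chloro-4-hydroxy-4-{(2R)-2-[(2S,4S)-4-methyl-5-oxooxolan-2-yl]-3,4-dihydro-2H-pyrrol-5-yl}octan-3-yl]-3-methylfuran-2(5H)-one, via amino ketone 26 (not isolated)
Conditions: Zn dust, AcOH/EtOH, 0 → 40 °C; then aq. NaHCO3
Reagents that add atoms: none
Why: Nitro reduction with zinc in acetic acid gives the primary amine, which under the acidic conditions condenses at once with the C9a ketone (five-membered cyclic imine, ring B), so C3 keeps its configuration and the amine has no chance to attack a lactone.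

Step 14
Reactants: 27 (5R)-5-[(3S,4R)-8-chloro-4-hydroxy-4-{(2R)-2-[(2S,4S)-4-methyl-5-oxooxolan-2-yl]-3,4-dihydro-2H-pyrrol-5-yl}octan-3-yl]-3-methylfuran-2(5H)-one
Product: 30 target CNP0186848.1, via alkyl iodide 28 (not isolated), via bicyclic enamine 29 (not isolated)
Conditions: NaI (3 equiv), iPr2NEt (3 equiv), MeCN (0.01 M), 70 °C
Reagents that add atoms: none
Why: Finkelstein exchange and intramolecular N-alkylation of the cyclic imine close ring A and, after loss of HI, give the tertiary enamine, whose C1 adds in an intramolecular Stork enamine Michael reaction to the butenolide on the face that carries the tether (ring C, cis-fused ring D, C12 R), while protonation of the lactone enolate from the convex face puts the C13 methyl on the concave face (C13 R) and proton loss from C1 restores the C9a=C1 enamine.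

## Compound list

1 | (S)-4-benzyl-1,3-oxazolidin-2-one | O=C1N[C@@H](Cc2ccccc2)CO1 | starting material
2 | butanoyl chloride | CCCC(Cl)=O | starting material
3 | (S)-4-benzyl-3-butanoyl-1,3-oxazolidin-2-one | CCCC(=O)N1[C@@H](Cc2ccccc2)COC1=O | intermediate
4 | acrolein (prop-2-enal) | C=CC=O | starting material
5 | (S)-4-benzyl-3-[(2S,3R)-2-ethyl-3-hydroxypent-4-enoyl]-1,3-oxazolidin-2-one | CC[C@H](C(=O)N1[C@@H](Cc2ccccc2)COC1=O)[C@H](O)C=C | intermediate
6 | (2S,3R)-2-ethyl-3-hydroxy-N-methoxy-N-methylpent-4-enamide | CC[C@H](C(=O)N(C)OC)[C@H](O)C=C | intermediate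
7 | methoxyallene (1-methoxypropa-1,2-diene) | COC=C=C | starting material
8 | 1-lithio-1-methoxyallene | [Li]C(OC)=C=C | intermediate
9 | (5S,6R)-5-ethyl-6-hydroxy-3-methoxyocta-1,2,7-trien-4-one | C=C=C(OC)C(=O)[C@@H](CC)[C@H](O)C=C | intermediate
10 | 1-bromo-4-chlorobutane | ClCCCCBr | starting material
11 | 4-chlorobutylmagnesium bromide | ClCCCC[Mg]Br | intermediate
12 | (4R,5S,6R)-4-(4-chlorobutyl)-5-ethyl-3-methoxyocta-1,2,7-triene-4,6-diol | C=C=C(OC)[C@@](O)(CCCCCl)[C@@H](CC)[C@H](O)C=C | intermediate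
13 | (4R,5S,6R)-4-(4-chlorobutyl)-5-ethyl-4,6-dihydroxyocta-1,7-dien-3-one | C=CC(=O)[C@@](O)(CCCCCl)[C@@H](CC)[C@H](O)C=C | intermediate
14 | nitromethane | C[N+](=O)[O-] | starting material
15 | (5R,6S,7R)-5-(4-chlorobutyl)-6-ethyl-5,7-dihydroxy-1-nitronon-8-en-4-one | [O-][N+](=O)CCCC(=O)[C@@](O)(CCCCCl)[C@@H](CC)[C@H](O)C=C | intermediate
16 | methacrylic anhydride | CC(=C)C(=O)OC(=O)C(C)=C | starting material
17 | (3R,4S,5R)-5-(4-chlorobutyl)-4-ethyl-5-hydroxy-9-nitro-6-oxonon-1-en-3-yl 2-methylprop-2-enoate | [O-][N+](=O)CCCC(=O)[C@@](O)(CCCCCl)[C@@H](CC)[C@H](OC(=O)C(C)=C)C=C | intermediate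
18 | (5R)-5-[(3S,4R)-4-(4-chlorobutyl)-4-hydroxy-8-nitro-5-oxooctan-3-yl]-3-methylfuran-2(5H)-one | [O-][N+](=O)CCCC(=O)[C@@](O)(CCCCCl)[C@@H](CC)[C@@H]1OC(=O)C(C)=C1 | intermediate
19 | (R)-4-benzyl-3-propanoyl-1,3-oxazolidin-2-one | CCC(=O)N1[C@H](Cc2ccccc2)COC1=O | starting material
20 | allyl iodide (3-iodoprop-1-ene) | C=CCI | starting material
21 | (R)-4-benzyl-3-[(2S)-2-methylpent-4-enoyl]-1,3-oxazolidin-2-one | C=CC[C@H](C)C(=O)N1[C@H](Cc2ccccc2)COC1=O | intermediate
22 | methyl (2S)-2-methylpent-4-enoate | C=CC[C@H](C)C(=O)OC | intermediate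
23 | methyl (2S)-2-methyl-4-oxobutanoate | O=CC[C@H](C)C(=O)OC | intermediate
24 | methyl (2S,4S,5R,9R,10S)-9-(4-chlorobutyl)-4,9-dihydroxy-2-methyl-10-[(2R)-4-methyl-5-oxo-2,5-dihydrofuran-2-yl]-5-nitro-8-oxododecanoate | [O-][N+](=O)[C@@H]([C@@H](O)C[C@H](C)C(=O)OC)CCC(=O)[C@@](O)(CCCCCl)[C@@H](CC)[C@@H]1OC(=O)C(C)=C1 | intermediate
25 | (5R)-5-[(3S,4R,8R)-4-(4-chlorobutyl)-4-hydroxy-8-[(2S,4S)-4-methyl-5-oxooxolan-2-yl]-8-nitro-5-oxooctan-3-yl]-3-methylfuran-2(5H)-one | [O-][N+](=O)[C@@H]([C@@H]1C[C@H](C)C(=O)O1)CCC(=O)[C@@](O)(CCCCCl)[C@@H](CC)[C@@H]1OC(=O)C(C)=C1 | intermediate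
26 | (5R)-5-[(3S,4R,8R)-8-amino-4-(4-chlorobutyl)-4-hydroxy-8-[(2S,4S)-4-methyl-5-oxooxolan-2-yl]-5-oxooctan-3-yl]-3-methylfuran-2(5H)-one | N[C@@H]([C@@H]1C[C@H](C)C(=O)O1)CCC(=O)[C@@](O)(CCCCCl)[C@@H](CC)[C@@H]1OC(=O)C(C)=C1 | intermediate
27 | (5R)-5-[(3S,4R)-8-chloro-4-hydroxy-4-{(2R)-2-[(2S,4S)-4-methyl-5-oxooxolan-2-yl]-3,4-dihydro-2H-pyrrol-5-yl}octan-3-yl]-3-methylfuran-2(5H)-one | ClCCCC[C@@](O)([C@@H](CC)[C@@H]1OC(=O)C(C)=C1)C1=N[C@H](CC1)[C@@H]1C[C@H](C)C(=O)O1 | intermediate
28 | (5R)-5-[(3S,4R)-4-hydroxy-8-iodo-4-{(2R)-2-[(2S,4S)-4-methyl-5-oxooxolan-2-yl]-3,4-dihydro-2H-pyrrol-5-yl}octan-3-yl]-3-methylfuran-2(5H)-one | ICCCC[C@@](O)([C@@H](CC)[C@@H]1OC(=O)C(C)=C1)C1=N[C@H](CC1)[C@@H]1C[C@H](C)C(=O)O1 | intermediate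
29 | (5R)-5-{(1S)-1-[(3R,9R)-9-hydroxy-3-[(2S,4S)-4-methyl-5-oxooxolan-2-yl]-2,3,6,7,8,9-hexahydro-5H-pyrrolo[1,2-a]azepin-9-yl]propyl}-3-methylfuran-2(5H)-one | CC[C@@H]([C@@H]1OC(=O)C(C)=C1)[C@]2(O)CCCCN3C2=CC[C@@H]3[C@@H]1C[C@H](C)C(=O)O1 | intermediate
30 | target CNP0186848.1: pentacyclic 9-hydroxy enamine, rings A–E as defined above (3R,9R,10S,11R,12R,13R,18S,20S in the position numbering used here) | CC[C@H]1[C@@H]2OC(=O)[C@H](C)[C@@H]2C2=C3N(CCCC[C@]31O)[C@@H]([C@@H]1C[C@H](C)C(=O)O1)C2 | target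

## Step count and risks

Total steps: 14. Longest linear sequence: 11 (steps 1–8, then 12–14); the aldehyde branch (steps 9–11) joins at step 12.

The three steps most likely to fail:

**Step 12 (anti-selective nitroaldol joining 18 and 23).** A functionalised nitroalkane with a free tertiary alcohol, a ketone and a butenolide is outside the usual substrate range, so diastereo- and enantiocontrol at C3/C18 is uncertain. The fallback replaces the aldol-type bond formation by acylation–reduction; it sets out from 18 (using 23) and comes back at 24. Aldehyde 23 is oxidised (NaClO2, NaH2PO4, 2-methylbut-2-ene) to (3S)-4-methoxy-3-methyl-4-oxobutanoic acid F4 and activated with carbonyldiimidazole to the acyl imidazole F5. The nitronate of 18 (DBU) is C-acylated by F5 to give the α-nitro ketone F6, whose nitro-bearing carbon epimerises freely. Asymmetric transfer hydrogenation with RuCl(TsDPEN)(p-cymene), whichever enantiomer leads to the 18S alcohol, in HCO2H/Et3N, run as a dynamic kinetic resolution, then sets C18 and C3 together to give 24. Lactonisation as in step 12 then gives 25.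

**Step 5 (chelation-controlled Grignard addition to the methoxyallenyl ketone).** Enolisation, conjugate addition to the allenyl ketone, cyclisation of the β-hydroxy allenyl ketone 9, or incomplete chelation control at C9 could all intervene. The fallback reverses the order of the two carbon–carbon bond formations and uses Felkin–Anh instead of chelation control; it sets out from 6 and comes back at 13. Amide 6 is silylated (TBSOTf, 2,6-lutidine) to the silyl ether F1, which reacts with Grignard reagent 11 to give the chlorobutyl ketone F2. Addition of 1-lithio-1-methoxyallene 8, with chelation shut off, occurs anti to the C11 branch and gives the allenyl carbinol F3 with the same C9 configuration. Aqueous HCl followed by HF·pyridine hydrolyses the enol ether and removes the silyl group to give 13.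

**Step 14 (cascade N-alkylation and enamine Michael addition).** Seven-membered ring closure by an imine nitrogen is slow and competes with intermolecular alkylation, and the α-hydroxy imine could rearrange on prolonged heating. The fallback reverses the order of ring formation (ring C before ring A) in two separate operations; it sets out from 27 and comes back at 30. Heating 27 with AcOH (0.2 equiv) in toluene at 80 °C lets the N–H enamine tautomer of the pyrroline add to the butenolide first (aza-ene-type Michael addition), giving the tricyclic imine F7 with ring C and the cis-fused lactone in place. NaI in acetone converts it to the iodide F8, and heating with iPr2NEt in MeCN closes ring A on the now rigid imine; deprotonation at C1 gives 30.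

## Further compounds

F1 | step 5 | (2S,3R)-3-[(tert-butyldimethylsilyl)oxy]-2-ethyl-N-methoxy-N-methylpent-4-enamide | CC[C@H](C(=O)N(C)OC)[C@H](O[Si](C)(C)C(C)(C)C)C=C
F2 | step 5 | (6S,7R)-7-[(tert-butyldimethylsilyl)oxy]-1-chloro-6-ethylnon-8-en-5-one | ClCCCCC(=O)[C@@H](CC)[C@H](O[Si](C)(C)C(C)(C)C)C=C
F3 | step 5 | (4R,5S,6R)-6-[(tert-butyldimethylsilyl)oxy]-4-(4-chlorobutyl)-5-ethyl-3-methoxyocta-1,2,7-trien-4-ol | C=C=C(OC)[C@@](O)(CCCCCl)[C@@H](CC)[C@H](O[Si](C)(C)C(C)(C)C)C=C
F4 | step 12 | (3S)-4-methoxy-3-methyl-4-oxobutanoic acid | OC(=O)C[C@H](C)C(=O)OC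
F5 | step 12 | methyl (2S)-4-(1H-imidazol-1-yl)-2-methyl-4-oxobutanoate | O=C(C[C@H](C)C(=O)OC)n1ccnc1
F6 | step 12 | methyl (2S,9R,10S)-9-(4-chlorobutyl)-9-hydroxy-2-methyl-10-[(2R)-4-methyl-5-oxo-2,5-dihydrofuran-2-yl]-5-nitro-4,8-dioxododecanoate (C5 configurationally labile) | [O-][N+](=O)C(C(=O)C[C@H](C)C(=O)OC)CCC(=O)[C@@](O)(CCCCCl)[C@@H](CC)[C@@H]1OC(=O)C(C)=C1
F7 | step 14 | tricyclic imine (N4=C9a imine, C1–C12 bond closed, cis-fused ring D, 9-hydroxy, 9-(4-chlorobutyl); C1 epimers) | CC[C@H]1[C@@H]2OC(=O)[C@H](C)[C@@H]2C2C[C@@H](N=C2[C@@]1(O)CCCCCl)[C@@H]1C[C@H](C)C(=O)O1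
F8 | step 14 | tricyclic imine iodide (4-iodobutyl analogue of F7) | CC[C@H]1[C@@H]2OC(=O)[C@H](C)[C@@H]2C2C[C@@H](N=C2[C@@]1(O)CCCCI)[C@@H]1C[C@H](C)C(=O)O1
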